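**Plan**

1. Retrosynthesis: the seven O–CH3 bonds are cut last. Then come the stilbene C=C (Horner–Wadsworth–Emmons, back to a C5 ester on ring B), the C2–aryl bond (decarboxylative arylation of a C2 carboxylic acid, a helper not present in the target), the ring-closing C3–C3a bond (photochemical), the C2=C3 bond (aldol condensation) and the O1–CH2 bond (Williamson).
2. Forward: ring B and all three outer aryl rings are bought. O1–C2 and C2=C3 are made first, the dihydrofuran ring is closed in one photochemical step, the catechol ring is attached at C2, and the styryl arm is grown from the C5 ester.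
3. Enabling feature: in the aryl vinyl ether the ring-B bond C3a=C7a, a lone pair on O1 and the C2=C3 bond form a six-electron 1-oxa-triene. Light closes C3–C3a, and the dearomatized carbonyl ylide (anionic end at C2, stabilized by the C2 carbonyl helper) rearomatizes by a 1,4-hydrogen shift.
4. Stereochemistry: C3 is created in the photocyclization under the influence of an (S)-4-benzyloxazolidinone on the C2 carbonyl; the C3 epimers are diastereomers and are separated. C2 is set trans to C3 by substrate control when the C2 radical is arylated. The (E)-alkene comes from the olefination.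

Key step: step 4

Remark: atom numbers are those of the 2,3-dihydro-1-benzofuran core (O1, C2, C3, C3a, C4 to C7, C7a; ring B is the benzo ring); the sense of facial induction by the oxazolidinone in step 4 cannot be predicted with certainty, so the (S)-auxiliary is assumed to favour the 3S series and its (R)-antipode would be used otherwise.

**Route**

Step 1
Reactants: 1 methyl 4-hydroxy-2-methoxybenzoate; 2 (S)-4-benzyl-3-(chloroacetyl)oxazolidin-2-one
Product: 3 (S)-4-benzyl-3-{[3-methoxy-4-(methoxycarbonyl)phenoxy]acetyl}oxazolidin-2-one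
Conditions: K2CO3, MeCN, 50 °C
Reagents that add atoms: none
Why: Williamson ether synthesis in which the phenoxide displaces chloride at the activated α-carbon of the chloroacetyl imide, the mild carbonate base being expected to leave the imide and the methyl ester intact.

Step 2
Reactants: 3 (S)-4-benzyl-3-{[3-methoxy-4-(methoxycarbonyl)phenoxy]acetyl}oxazolidin-2-one; 4 3,5-dimethoxybenzaldehyde
Product: 5 (4S)-4-benzyl-3-{(2S,3R)-3-(3,5-dimethoxyphenyl)-3-hydroxy-2-[3-methoxy-4-(methoxycarbonyl)phenoxy]propanoyl}oxazolidin-2-one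
Conditions: n-Bu2BOTf, i-Pr2NEt, CH2Cl2, −78 → 0 °C; then pH 7 buffer, MeOH, H2O2, 0 °C
Reagents that add atoms: none
Why: boron-mediated Evans syn-aldol addition through a closed chair transition state should give the (2S,3R) adduct, and since both new centers are removed in step 3 only conversion matters.

Step 3
Reactants: 5 (4S)-4-benzyl-3-{(2S,3R)-3-(3,5-dimethoxyphenyl)-3-hydroxy-2-[3-methoxy-4-(methoxycarbonyl)phenoxy]propanoyl}oxazolidin-2-one
Product: 7 (4S)-4-benzyl-3-{(2Z)-3-(3,5-dimethoxyphenyl)-2-[3-methoxy-4-(methoxycarbonyl)phenoxy]prop-2-enoyl}oxazolidin-2-one, via mesylate 6 (not isolated)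
Conditions: MsCl, Et3N, CH2Cl2, 0 °C; then DBU, 0 → 20 °C
Reagents that add atoms: none
Why: O-sulfonylation followed by E1cB elimination through the imide enolate should give the conjugated 2-aryloxy-enoyl imide, mainly as the (Z)-isomer with the aryl group anti to the carbonyl, a geometry that is not critical because it equilibrates under irradiation.

Step 4
Reactants: 7 (4S)-4-benzyl-3-{(2Z)-3-(3,5-dimethoxyphenyl)-2-[3-methoxy-4-(methoxycarbonyl)phenoxy]prop-2-enoyl}oxazolidin-2-one
Product: 10 (4S)-4-benzyl-3-{[(2S,3S)-3-(3,5-dimethoxyphenyl)-6-methoxy-5-(methoxycarbonyl)-2,3-dihydro-1-benzofuran-2-yl]carbonyl}oxazolidin-2-one, via carbonyl ylide 8 (not isolated), via cis imide 9 (not isolated)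
Conditions: hν (300–350 nm, Pyrex), degassed PhMe (0.01 M), 20 °C; then DBU (0.2 equiv), 20 °C; chromatographic separation of the C3 epimers
Reagents that add atoms: none
Why: Proposed new method: irradiation of the 2-aryloxy-enoyl imide should bring about a conrotatory six-electron closure of the triad C3a=C7a–O1–C2=C3 between C3 and C3a, giving carbonyl ylide 8 in which ring B is dearomatized and the anionic end at C2 is an imide enolate; the closest known reaction type is the heteroatom-directed photoarylation (six-electron photocyclization) of 2-aryloxyenones to dihydrobenzofurans, and new here are the acyclic cinnamoyl imide and the use of the oxazolidinone for facial control. The ylide collapses by a suprafacial 1,4-hydrogen shift from C3a to C2, so that regained aromaticity of ring B drives the step, and the (Z)-alkene thereby gives first the 2,3-cis imide 9. The dihydrofuran ring is closed by an excited-state electrocyclization, which in ground-state terms would be a disfavoured 5-endo-trig attack on C3 and which avoids an ionic C3 centre altogether (a cation there would take a hydride from C2, an anion would expel the aryloxide). C3 is set in the ring closure under the influence of the (S)-4-benzyl group, which shields one face of the enoyl plane so that the 3,5-dimethoxyphenyl group on the C3 terminus should turn to the open face as the bond forms, and since the two C3 epimers are diastereomers the 3S series is secured by chromatography whatever the level of induction. C2 is set by thermodynamic control, DBU epimerizing the cis imide through its enolate to the trans imide 10 (this center is reset in step 6). The step needs closure at C3a and not at C7, which the substrate secures because C7 lies between O1 and the 6-methoxy group that the 5-ester forces to point toward C7, and it needs exclusion of oxygen so that the ylide is not oxidized to the benzofuran.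

Step 5
Reactants: 10 (4S)-4-benzyl-3-{[(2S,3S)-3-(3,5-dimethoxyphenyl)-6-methoxy-5-(methoxycarbonyl)-2,3-dihydro-1-benzofuran-2-yl]carbonyl}oxazolidin-2-one
Product: 11 (2S,3S)-3-(3,5-dimethoxyphenyl)-6-methoxy-5-(methoxycarbonyl)-2,3-dihydro-1-benzofuran-2-carboxylic acid
Conditions: LiOH, H2O2, THF–H2O, 0 °C; then Na2SO3; then 1 M HCl
Reagents that add atoms: hydrogen peroxide, OO (as LiOOH; one oxygen becomes the acid OH)
Why: hydroperoxide-selective exocyclic cleavage of the N-acyl oxazolidinone (standard auxiliary removal) should free the acid and the recoverable auxiliary without touching the hindered aryl methyl ester or C3.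

Step 6
Reactants: 11 (2S,3S)-3-(3,5-dimethoxyphenyl)-6-methoxy-5-(methoxycarbonyl)-2,3-dihydro-1-benzofuran-2-carboxylic acid; 12 4-bromo-1,2-dimethoxybenzene
Product: 13 methyl (2S,3S)-2-(3,4-dimethoxyphenyl)-3-(3,5-dimethoxyphenyl)-6-methoxy-2,3-dihydro-1-benzofuran-5-carboxylate
Conditions: [Ir(dF(CF3)ppy)2(dtbbpy)]PF6 (1 mol %), NiCl2·glyme (10 mol %), dtbbpy (15 mol %), Cs2CO3, DMF, 450 nm LEDs, 25 °C
Reagents that add atoms: none
Why: metallaphotoredox decarboxylative arylation of an α-oxy acid, in which the photo-oxidized carboxylate loses CO2, the planar C2 radical is captured by the aryl–nickel species and the aryl group is delivered anti to the C3 aryl group (substrate control, also the thermodynamic trans isomer), so that the former C2 configuration is erased and C2 is set as S.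

Step 7
Reactants: 13 methyl (2S,3S)-2-(3,4-dimethoxyphenyl)-3-(3,5-dimethoxyphenyl)-6-methoxy-2,3-dihydro-1-benzofuran-5-carboxylate
Product: 14 [(2S,3S)-2-(3,4-dimethoxyphenyl)-3-(3,5-dimethoxyphenyl)-6-methoxy-2,3-dihydro-1-benzofuran-5-yl]methanol
Conditions: i-Bu2AlH, CH2Cl2, −78 → 0 °C; aqueous potassium sodium tartrate work-up
Reagents that add atoms: none
Why: hydride reduction of the aryl methyl ester to the benzylic alcohol, no other reducible group being present and neither stereocenter being adjacent to the reacting carbon.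

Step 8
Reactants: 14 [(2S,3S)-2-(3,4-dimethoxyphenyl)-3-(3,5-dimethoxyphenyl)-6-methoxy-2,3-dihydro-1-benzofuran-5-yl]methanol
Product: 15 (2S,3S)-2-(3,4-dimethoxyphenyl)-3-(3,5-dimethoxyphenyl)-6-methoxy-2,3-dihydro-1-benzofuran-5-carbaldehyde
Conditions: MnO2, CH2Cl2, 20 °C
Reagents that add atoms: none
Why: MnO2 should oxidize the electron-rich benzylic alcohol selectively to the aldehyde under neutral conditions that cannot epimerize C2 or C3.

Step 9
Reactants: 15 (2S,3S)-2-(3,4-dimethoxyphenyl)-3-(3,5-dimethoxyphenyl)-6-methoxy-2,3-dihydro-1-benzofuran-5-carbaldehyde; 16 diethyl (3,5-dimethoxybenzyl)phosphonate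
Product: 17 (2S,3S)-2-(3,4-dimethoxyphenyl)-3-(3,5-dimethoxyphenyl)-5-[(E)-2-(3,5-dimethoxyphenyl)ethenyl]-6-methoxy-2,3-dihydro-1-benzofuran
Conditions: NaH, THF, 0 → 20 °C
Reagents that add atoms: none
Why: Horner–Wadsworth–Emmons olefination of the aldehyde with the benzylic phosphonate anion should give the (E)-stilbene, since the semi-stabilized carbanion adds reversibly and eliminates through the anti oxaphosphetane.

Step 10
Reactants: 17 (2S,3S)-2-(3,4-dimethoxyphenyl)-3-(3,5-dimethoxyphenyl)-5-[(E)-2-(3,5-dimethoxyphenyl)ethenyl]-6-methoxy-2,3-dihydro-1-benzofuran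
Product: 18 (2S,3S)-2-(3,4-dihydroxyphenyl)-3-(3,5-dihydroxyphenyl)-5-[(E)-2-(3,5-dihydroxyphenyl)ethenyl]-2,3-dihydro-1-benzofuran-6-ol
Conditions: BBr3 (excess), CH2Cl2, −78 → 0 °C; then MeOH, H2O
Reagents that add atoms: none
Why: BBr3 cleaves the seven aryl methyl ethers by bromide attack on the methyl group of each boron-complexed ether, while complexation makes the rings electron-poor and should thereby protect the benzylic C2–O1 bond and the stilbene at low temperature, any reversible opening at C2 re-closing to the thermodynamically preferred trans isomer.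

**Compound list**

1 | methyl 4-hydroxy-2-methoxybenzoate | COC(=O)c1ccc(O)cc1OC | starting material
2 | (S)-4-benzyl-3-(chloroacetyl)oxazolidin-2-one | O=C(CCl)N1C(=O)OC[C@@H]1Cc1ccccc1 | starting material
3 | (S)-4-benzyl-3-{[3-methoxy-4-(methoxycarbonyl)phenoxy]acetyl}oxazolidin-2-one | COC(=O)c1ccc(OCC(=O)N2C(=O)OC[C@@H]2Cc2ccccc2)cc1OC | intermediate
4 | 3,5-dimethoxybenzaldehyde | COc1cc(C=O)cc(OC)c1 | starting material
5 | (4S)-4-benzyl-3-{(2S,3R)-3-(3,5-dimethoxyphenyl)-3-hydroxy-2-[3-methoxy-4-(methoxycarbonyl)phenoxy]propanoyl}oxazolidin-2-one (syn aldol adduct) | COc1cc(cc(OC)c1)[C@@H](O)[C@H](Oc1ccc(C(=O)OC)c(OC)c1)C(=O)N1C(=O)OC[C@@H]1Cc1ccccc1 | intermediate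
6 | 3-O-methanesulfonate of 5, same configuration (2S,3R,4S) | COc1cc(cc(OC)c1)[C@@H](OS(C)(=O)=O)[C@H](Oc1ccc(C(=O)OC)c(OC)c1)C(=O)N1C(=O)OC[C@@H]1Cc1ccccc1 | intermediate (not isolated)
7 | (4S)-4-benzyl-3-{(2Z)-3-(3,5-dimethoxyphenyl)-2-[3-methoxy-4-(methoxycarbonyl)phenoxy]prop-2-enoyl}oxazolidin-2-one | COc1cc(cc(OC)c1)/C=C(\Oc1ccc(C(=O)OC)c(OC)c1)C(=O)N1C(=O)OC[C@@H]1Cc1ccccc1 | intermediate
8 | carbonyl ylide: zwitterion with ring B dearomatized (C3a sp3 and bearing H, O1 as oxocarbenium toward C7a, C2 as the imide enolate carbon); C3 configured as in 10; both C3a epimers, a center that is lost on rearomatization | COC(=O)C1=CC2[C@H](c3cc(OC)cc(OC)c3)[C-](C(=O)N3C(=O)OC[C@@H]3Cc3ccccc3)[O+]=C2C=C1OC | intermediate (not isolated)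
9 | (4S)-4-benzyl-3-{[(2R,3S)-3-(3,5-dimethoxyphenyl)-6-methoxy-5-(methoxycarbonyl)-2,3-dihydro-1-benzofuran-2-yl]carbonyl}oxazolidin-2-one (2,3-cis) | COC(=O)c1cc2c(cc1OC)O[C@@H](C(=O)N1C(=O)OC[C@@H]1Cc1ccccc1)[C@H]2c1cc(OC)cc(OC)c1 | intermediate (not isolated)
10 | (4S)-4-benzyl-3-{[(2S,3S)-3-(3,5-dimethoxyphenyl)-6-methoxy-5-(methoxycarbonyl)-2,3-dihydro-1-benzofuran-2-yl]carbonyl}oxazolidin-2-one (2,3-trans) | COC(=O)c1cc2c(cc1OC)O[C@H](C(=O)N1C(=O)OC[C@@H]1Cc1ccccc1)[C@H]2c1cc(OC)cc(OC)c1 | intermediate
11 | (2S,3S)-3-(3,5-dimethoxyphenyl)-6-methoxy-5-(methoxycarbonyl)-2,3-dihydro-1-benzofuran-2-carboxylic acid | COC(=O)c1cc2c(cc1OC)O[C@H](C(=O)O)[C@H]2c1cc(OC)cc(OC)c1 | intermediate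
12 | 4-bromo-1,2-dimethoxybenzene | COc1ccc(Br)cc1OC | starting material
13 | methyl (2S,3S)-2-(3,4-dimethoxyphenyl)-3-(3,5-dimethoxyphenyl)-6-methoxy-2,3-dihydro-1-benzofuran-5-carboxylate | COC(=O)c1cc2c(cc1OC)O[C@H](c1ccc(OC)c(OC)c1)[C@H]2c1cc(OC)cc(OC)c1 | intermediate
14 | [(2S,3S)-2-(3,4-dimethoxyphenyl)-3-(3,5-dimethoxyphenyl)-6-methoxy-2,3-dihydro-1-benzofuran-5-yl]methanol | OCc1cc2c(cc1OC)O[C@H](c1ccc(OC)c(OC)c1)[C@H]2c1cc(OC)cc(OC)c1 | intermediate
15 | (2S,3S)-2-(3,4-dimethoxyphenyl)-3-(3,5-dimethoxyphenyl)-6-methoxy-2,3-dihydro-1-benzofuran-5-carbaldehyde | O=Cc1cc2c(cc1OC)O[C@H](c1ccc(OC)c(OC)c1)[C@H]2c1cc(OC)cc(OC)c1 | intermediate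
16 | diethyl (3,5-dimethoxybenzyl)phosphonate | CCOP(=O)(Cc1cc(OC)cc(OC)c1)OCC | starting material
17 | (2S,3S)-2-(3,4-dimethoxyphenyl)-3-(3,5-dimethoxyphenyl)-5-[(E)-2-(3,5-dimethoxyphenyl)ethenyl]-6-methoxy-2,3-dihydro-1-benzofuran | COc1cc(/C=C/c2cc3c(cc2OC)O[C@H](c2ccc(OC)c(OC)c2)[C@H]3c2cc(OC)cc(OC)c2)cc(OC)c1 | intermediate
18 | (2S,3S)-2-(3,4-dihydroxyphenyl)-3-(3,5-dihydroxyphenyl)-5-[(E)-2-(3,5-dihydroxyphenyl)ethenyl]-2,3-dihydro-1-benzofuran-6-ol | Oc1cc(O)cc(/C=C/c2cc3c(cc2O)O[C@H](c2ccc(O)c(O)c2)[C@H]3c2cc(O)cc(O)c2)c1 | target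

**Step count and risks**

Total step count: 10. Longest linear sequence: 10 steps (from 1 to 18; compounds 2, 4, 12 and 16 enter as purchased reagents).

Steps most likely to fail:

1. Step 4 (carries the label). What may go wrong: ring closure at C7 instead of C3a, unproductive E/Z isomerization or dimerization of the enoyl imide in place of cyclization, and weak facial selection that leaves the 3S diastereomer as the minor one. Fallback (known chemistry, the ring is closed through C2–C3 instead): it sets out from 1 and comes back to the route at 13. Friedel–Crafts ortho-acylation of 1 with 3,5-dimethoxybenzoyl chloride (TiCl4) should give methyl 5-(3,5-dimethoxybenzoyl)-4-hydroxy-2-methoxybenzoate F1. O-Alkylation with 3,4-dimethoxybenzyl chloride (K2CO3, DMF) gives methyl 5-(3,5-dimethoxybenzoyl)-4-[(3,4-dimethoxybenzyl)oxy]-2-methoxybenzoate F2. Condensation with hydrazine gives the hydrazone F3, and MnO2 oxidation gives the diaryldiazomethane F4. With Rh2(S-PTAD)4 (or its antipode, chosen to deliver 3S) the donor/donor carbene inserts enantioselectively into the benzylic O–CH2 bond and gives the 2,3-cis dihydrobenzofuran methyl (2R,3S)-2-(3,4-dimethoxyphenyl)-3-(3,5-dimethoxyphenyl)-6-methoxy-2,3-dihydro-1-benzofuran-5-carboxylate F5. CF3CO2H then equilibrates C2 through the benzylic cation to the trans isomer 13.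

2. Step 6. What may go wrong: β-hydride elimination at the nickel alkyl (aromatization toward the benzofuran), slow oxidative addition of the electron-rich aryl bromide, or insufficient trans selectivity. Fallback (thermal, reductive radical generation from an activated ester and a boron aryl donor in place of photo-oxidation of the free acid): it sets out from 11 and comes back at 13. Esterification of 11 with N-hydroxytetrachlorophthalimide (N,N'-diisopropylcarbodiimide, CH2Cl2) gives the redox-active ester F6. Nickel-catalysed decarboxylative Suzuki-type coupling with commercial (3,4-dimethoxyphenyl)boronic acid (NiCl2·6H2O, bathophenanthroline, Et3N, dioxane–DMF, 75 °C) gives 13. Any cis isomer would be equilibrated to trans with CF3CO2H.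

3. Step 10. What may go wrong: ionization of the benzylic C2–O1 bond and cationic oligomerization of the electron-rich stilbene under the Lewis acid, or incomplete cleavage of seven ethers. Fallback (the demethylation is moved ahead of the olefination, and the last step becomes a fluoride desilylation): it sets out from 15 and comes back at 18. BBr3 on 15, which has no stilbene and whose ring B is deactivated by the formyl group, gives the pentahydroxy aldehyde F7. Silylation (t-BuMe2SiCl, imidazole, DMF) gives the penta-silyl ether F8. (3,5-Dihydroxybenzyl)triphenylphosphonium bromide F9, made in one operation from commercial 3,5-dihydroxybenzyl alcohol and Ph3P·HBr, is deprotonated in situ with excess LiN(SiMe3)2 and used in a Wittig reaction with F8. Iodine-catalysed Z to E isomerization then gives the penta-silylated stilbene F10; silyl scrambling would be harmless here. n-Bu4NF buffered with AcOH finally removes all silyl groups to give 18.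

**Further compounds**

F1 | step 4 | methyl 5-(3,5-dimethoxybenzoyl)-4-hydroxy-2-methoxybenzoate | COC(=O)c1cc(C(=O)c2cc(OC)cc(OC)c2)c(O)cc1OC
F2 | step 4 | methyl 5-(3,5-dimethoxybenzoyl)-4-[(3,4-dimethoxybenzyl)oxy]-2-methoxybenzoate | COC(=O)c1cc(C(=O)c2cc(OC)cc(OC)c2)c(OCc2ccc(OC)c(OC)c2)cc1OC
F3 | step 4 | hydrazone of F2 | COC(=O)c1cc(C(=NN)c2cc(OC)cc(OC)c2)c(OCc2ccc(OC)c(OC)c2)cc1OC
F4 | step 4 | diaryldiazomethane from F3 | COC(=O)c1cc(C(=[N+]=[N-])c2cc(OC)cc(OC)c2)c(OCc2ccc(OC)c(OC)c2)cc1OC
F5 | step 4 | methyl (2R,3S)-2-(3,4-dimethoxyphenyl)-3-(3,5-dimethoxyphenyl)-6-methoxy-2,3-dihydro-1-benzofuran-5-carboxylate (2,3-cis) | COC(=O)c1cc2c(cc1OC)O[C@@H](c1ccc(OC)c(OC)c1)[C@H]2c1cc(OC)cc(OC)c1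
F6 | step 6 | tetrachloro-N-hydroxyphthalimide ester of 11 (2S,3S) | COC(=O)c1cc2c(cc1OC)O[C@H](C(=O)ON1C(=O)c3c(Cl)c(Cl)c(Cl)c(Cl)c3C1=O)[C@H]2c1cc(OC)cc(OC)c1
F7 | step 10 | (2S,3S)-2-(3,4-dihydroxyphenyl)-3-(3,5-dihydroxyphenyl)-6-hydroxy-2,3-dihydro-1-benzofuran-5-carbaldehyde | O=Cc1cc2c(cc1O)O[C@H](c1ccc(O)c(O)c1)[C@H]2c1cc(O)cc(O)c1
F8 | step 10 | penta-O-(tert-butyldimethylsilyl) ether of F7 | O=Cc1cc2c(cc1O[Si](C)(C)C(C)(C)C)O[C@H](c1ccc(O[Si](C)(C)C(C)(C)C)c(O[Si](C)(C)C(C)(C)C)c1)[C@H]2c1cc(O[Si](C)(C)C(C)(C)C)cc(O[Si](C)(C)C(C)(C)C)c1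
F9 | step 10 | (3,5-dihydroxybenzyl)triphenylphosphonium bromide | Oc1cc(O)cc(C[P+](c2ccccc2)(c2ccccc2)c2ccccc2)c1.[Br-]
F10 | step 10 | (2S,3S)-penta-O-silylated (E)-stilbene with free 3,5-dihydroxystyryl ring | Oc1cc(O)cc(/C=C/c2cc3c(cc2O[Si](C)(C)C(C)(C)C)O[C@H](c2ccc(O[Si](C)(C)C(C)(C)C)c(O[Si](C)(C)C(C)(C)C)c2)[C@H]3c2cc(O[Si](C)(C)C(C)(C)C)cc(O[Si](C)(C)C(C)(C)C)c2)c1
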